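**Plan**

- Retrosynthesis (chromene numbering O1, C2, C3, C4, C4a, C5–C8, C8a): the C3=C4 bond of the pyran is cut by ring-closing olefin metathesis to a vinyl group on C4a and a 1,1-dimethylallyl ether on O1. The C8–prenyl bond is cut to a prenyl ether on O5 (para-Claisen–Cope). The C4a–vinyl, O1–C2 and C6–acyl bonds are cut back to 5-methoxyresorcinol and 4-hydroxyphenylacetonitrile.
- Enabling feature: C3 and C4 are two CH carbons of a cis olefin inside the six-membered pyran ring. C4 sits on arene carbon C4a and C3 on the hydrogen-free quaternary C2 carried by O1 at C8a, so both olefin halves can be attached beforehand to adjacent ring A positions.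
- Forward order: rings A and B are bought and joined by Hoesch acylation; the carbon between the two hydroxyls is iodinated and vinylated; the most acidic hydroxyl is etherified; metathesis then closes the pyran, the only ring formed in the route.
- The prenyl group is then relayed from O5 to C8, the only ring A carbon para to O5, which also returns the chelated C5 hydroxyl.
- Stereochemistry: the target has no stereocentre; the C3=C4 olefin is cis because it lies in the six-membered ring.

Key step: step 6

**Step 1**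
Reactants: 1 5-methoxybenzene-1,3-diol; 2 2-(4-hydroxyphenyl)acetonitrile
Product: 4 1-(2,4-dihydroxy-6-methoxyphenyl)-2-(4-hydroxyphenyl)ethan-1-one, via ketiminium chloride 3 (not isolated)
Conditions: ZnCl2 (0.2 equiv), HCl (g), Et2O, 0 °C; then H2O, reflux
Reagents that add atoms: water, O
Why: Hoesch acylation, in which the nitrilium electrophile should attack the ring carbon of 1 that is para to one hydroxyl and ortho to the methoxyl (the symmetric 2,6-dihydroxy-4-methoxy isomer is the expected minor product and is removed), and hydrolysis of salt 3 gives the ketone.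

**Step 2**
Reactants: 4 1-(2,4-dihydroxy-6-methoxyphenyl)-2-(4-hydroxyphenyl)ethan-1-one
Product: 5 1-(2,4-dihydroxy-3-iodo-6-methoxyphenyl)-2-(4-hydroxyphenyl)ethan-1-one
Conditions: I2 (1.0 equiv), NaHCO3, THF–H2O, 0 °C
Reagents that add atoms: iodine, II
Why: Electrophilic aromatic iodination of the resorcinol-type phenoxide, which should go to the carbon flanked by both hydroxyls (the future C4a) as in the formation of 2-iodoresorcinol under these conditions, with ring B and the carbon next to the methoxyl far less reactive.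

**Step 3**
Reactants: 5 1-(2,4-dihydroxy-3-iodo-6-methoxyphenyl)-2-(4-hydroxyphenyl)ethan-1-one
Product: 6 1-(3-ethenyl-2,4-dihydroxy-6-methoxyphenyl)-2-(4-hydroxyphenyl)ethan-1-one
Conditions: tributyl(vinyl)stannane, Pd(PPh3)4 (5 mol %), DMF, 80 °C
Reagents that add atoms: tributyl(vinyl)stannane, C=C[Sn](CCCC)(CCCC)CCCC
Why: Stille cross-coupling of the aryl iodide under neutral conditions that tolerate the three free phenols and the ketone.

**Step 4**
Reactants: 7 2-methylbut-3-en-2-ol
Product: 8 methyl 2-methylbut-3-en-2-yl carbonate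
Conditions: ClCO2Me, pyridine, DMAP (cat.), CH2Cl2, 0 °C to rt
Reagents that add atoms: methyl chloroformate, COC(=O)Cl
Why: Carbonate formation by acylation of the tertiary allylic alcohol with a chloroformate, which makes the ionisable partner for step 5.

**Step 5**
Reactants: 6 1-(3-ethenyl-2,4-dihydroxy-6-methoxyphenyl)-2-(4-hydroxyphenyl)ethan-1-one; 8 methyl 2-methylbut-3-en-2-yl carbonate
Product: 9 1-{3-ethenyl-2-hydroxy-6-methoxy-4-[(2-methylbut-3-en-2-yl)oxy]phenyl}-2-(4-hydroxyphenyl)ethan-1-one
Conditions: 8 (1.1 equiv), Pd(PPh3)4 (2 mol %), THF, 0 °C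
Reagents that add atoms: none
Why: Tsuji–Trost allylic etherification, in which ionisation of 8 gives a (1,1-dimethylallyl)palladium cation and methoxide, the methoxide deprotonates the most acidic hydroxyl of 6 (para to the acyl group), and the phenoxide should attack the more substituted allyl terminus under kinetic control to give the tertiary ether, leaving the chelated hydroxyl and the less acidic ring B phenol free.

**Step 6**
Reactants: 9 1-{3-ethenyl-2-hydroxy-6-methoxy-4-[(2-methylbut-3-en-2-yl)oxy]phenyl}-2-(4-hydroxyphenyl)ethan-1-one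
Product: 10 1-(5-hydroxy-7-methoxy-2,2-dimethyl-2H-chromen-6-yl)-2-(4-hydroxyphenyl)ethan-1-one
Conditions: second-generation Grubbs catalyst RuCl2(=CHPh)(PCy3)(H2IMes) (5 mol %), CH2Cl2 (0.005 M), 40 °C
Reagents that add atoms: none
Why: Ring-closing olefin metathesis: the ruthenium benzylidene should exchange first onto the unhindered vinyl group on the future C4a, the new aryl-substituted alkylidene should add in a [2+2] sense to the neighbouring oxygen-bound 1,1-dimethylallyl olefin, and cycloreversion of the ruthenacyclobutane should release the C3=C4 bond of 10 and a ruthenium methylidene, with ethene as the only co-product. The closest known reaction type is the ring-closing metathesis of 2-vinylaryl allyl and 1,1-dimethylallyl ethers to 2H-chromenes. The pyran is closed as a six-membered ring by intramolecular alkene–alkylidene metathesis between two olefins held on adjacent ring A carbons through C4a and through O1 on C8a. No stereocentre is formed, and the new olefin can only be cis because it lies in the six-membered ring. The step needs chemoselectivity for metathesis over the thermal Claisen shift of the tertiary allyl ether to the free C8 position and over intermolecular styrene coupling; the low temperature, the high dilution and the gem-dimethyl group at C2 (no allylic hydrogen, compressed tether) should secure this, and the free phenols and the chelated ketone are tolerated by the catalyst.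

**Step 7**
Reactants: 10 1-(5-hydroxy-7-methoxy-2,2-dimethyl-2H-chromen-6-yl)-2-(4-hydroxyphenyl)ethan-1-one
Product: 11 2-{4-[(tert-butyldimethylsilyl)oxy]phenyl}-1-(5-hydroxy-7-methoxy-2,2-dimethyl-2H-chromen-6-yl)ethan-1-one
Conditions: TBSCl (1.1 equiv), imidazole, DMF, 0 °C to rt
Reagents that add atoms: tert-butyldimethylsilyl chloride, CC(C)(C)[Si](C)(C)Cl
Why: Silyl ether formation, selective for the unhindered ring B phenol because the C5 hydroxyl is hydrogen-bonded to the ketone and flanked by two substituents.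

**Step 8**
Reactants: 11 2-{4-[(tert-butyldimethylsilyl)oxy]phenyl}-1-(5-hydroxy-7-methoxy-2,2-dimethyl-2H-chromen-6-yl)ethan-1-one
Product: 12 2-{4-[(tert-butyldimethylsilyl)oxy]phenyl}-1-{7-methoxy-2,2-dimethyl-5-[(3-methylbut-2-en-1-yl)oxy]-2H-chromen-6-yl}ethan-1-one
Conditions: 3-methylbut-2-en-1-ol, PPh3, DIAD, THF, 0 °C to rt
Reagents that add atoms: 3-methylbut-2-en-1-ol, CC(C)=CCO
Why: Mitsunobu etherification of the chelated C5 phenol with the primary allylic alcohol under neutral conditions (SN2 at the alkoxyphosphonium carbon gives the unrearranged prenyl ether), which spares the silyl ether and the chromene.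

**Step 9**
Reactants: 12 2-{4-[(tert-butyldimethylsilyl)oxy]phenyl}-1-{7-methoxy-2,2-dimethyl-5-[(3-methylbut-2-en-1-yl)oxy]-2H-chromen-6-yl}ethan-1-one
Product: 15 2-{4-[(tert-butyldimethylsilyl)oxy]phenyl}-1-[5-hydroxy-7-methoxy-2,2-dimethyl-8-(3-methylbut-2-en-1-yl)-2H-chromen-6-yl]ethan-1-one, via ortho-dienone 13 (not isolated), via para-dienone 14 (not isolated)
Conditions: N,N-diethylaniline, 195 °C, sealed tube, argon
Reagents that add atoms: none
Why: Para-Claisen rearrangement (aromatic Claisen then Cope), in which both ortho carbons of O5 (C6 and C4a) are substituted, so the first [3,3] shift gives the blocked dienone 13 (the C4a alternative converges), a second [3,3] shift carries the allyl unit to C8, the only ring A carbon that is para to O5 and bears hydrogen, and enolisation of 14 restores the arene and the chelated C5 hydroxyl with the prenyl group unrearranged after two allylic inversions.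

**Step 10**
Reactants: 15 2-{4-[(tert-butyldimethylsilyl)oxy]phenyl}-1-[5-hydroxy-7-methoxy-2,2-dimethyl-8-(3-methylbut-2-en-1-yl)-2H-chromen-6-yl]ethan-1-one
Product: 16 1-[5-hydroxy-7-methoxy-2,2-dimethyl-8-(3-methylbut-2-en-1-yl)-2H-chromen-6-yl]-2-(4-hydroxyphenyl)ethan-1-one
Conditions: TBAF, AcOH, THF, 0 °C
Reagents that add atoms: none
Why: Fluoride-mediated desilylation of the aryl silyl ether, buffered with acetic acid so that the phenols, the ketone, the prenyl group and the chromene are left untouched.

**Compound list**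

1 | 5-methoxybenzene-1,3-diol (5-methoxyresorcinol) | COc1cc(O)cc(O)c1 | starting material
2 | 2-(4-hydroxyphenyl)acetonitrile | N#CCc1ccc(O)cc1 | starting material
3 | 1-(2,4-dihydroxy-6-methoxyphenyl)-2-(4-hydroxyphenyl)ethan-1-iminium chloride | COc1cc(O)cc(O)c1C(=[NH2+])Cc1ccc(O)cc1.[Cl-] | intermediate (not isolated)
4 | 1-(2,4-dihydroxy-6-methoxyphenyl)-2-(4-hydroxyphenyl)ethan-1-one | COc1cc(O)cc(O)c1C(=O)Cc1ccc(O)cc1 | intermediate
5 | 1-(2,4-dihydroxy-3-iodo-6-methoxyphenyl)-2-(4-hydroxyphenyl)ethan-1-one | COc1cc(O)c(I)c(O)c1C(=O)Cc1ccc(O)cc1 | intermediate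
6 | 1-(3-ethenyl-2,4-dihydroxy-6-methoxyphenyl)-2-(4-hydroxyphenyl)ethan-1-one | COc1cc(O)c(C=C)c(O)c1C(=O)Cc1ccc(O)cc1 | intermediate
7 | 2-methylbut-3-en-2-ol | CC(C)(O)C=C | starting material
8 | methyl 2-methylbut-3-en-2-yl carbonate | COC(=O)OC(C)(C)C=C | intermediate
9 | 1-{3-ethenyl-2-hydroxy-6-methoxy-4-[(2-methylbut-3-en-2-yl)oxy]phenyl}-2-(4-hydroxyphenyl)ethan-1-one | COc1cc(OC(C)(C)C=C)c(C=C)c(O)c1C(=O)Cc1ccc(O)cc1 | intermediate
10 | 1-(5-hydroxy-7-methoxy-2,2-dimethyl-2H-chromen-6-yl)-2-(4-hydroxyphenyl)ethan-1-one | COc1cc2c(C=CC(C)(C)O2)c(O)c1C(=O)Cc1ccc(O)cc1 | intermediate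
11 | 2-{4-[(tert-butyldimethylsilyl)oxy]phenyl}-1-(5-hydroxy-7-methoxy-2,2-dimethyl-2H-chromen-6-yl)ethan-1-one | COc1cc2c(C=CC(C)(C)O2)c(O)c1C(=O)Cc1ccc(O[Si](C)(C)C(C)(C)C)cc1 | intermediate
12 | 2-{4-[(tert-butyldimethylsilyl)oxy]phenyl}-1-{7-methoxy-2,2-dimethyl-5-[(3-methylbut-2-en-1-yl)oxy]-2H-chromen-6-yl}ethan-1-one | COc1cc2c(C=CC(C)(C)O2)c(OCC=C(C)C)c1C(=O)Cc1ccc(O[Si](C)(C)C(C)(C)C)cc1 | intermediate
13 | 6-{2-[4-(tert-butyldimethylsilyloxy)phenyl]acetyl}-7-methoxy-2,2-dimethyl-6-(2-methylbut-3-en-2-yl)-2H-chromen-5(6H)-one (ortho-dienone, racemic) | COC1=CC2=C(C=CC(C)(C)O2)C(=O)C1(C(C)(C)C=C)C(=O)Cc1ccc(O[Si](C)(C)C(C)(C)C)cc1 | intermediate (not isolated)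
14 | 6-{2-[4-(tert-butyldimethylsilyloxy)phenyl]acetyl}-7-methoxy-2,2-dimethyl-8-(3-methylbut-2-en-1-yl)-2H-chromen-5(8H)-one (para-dienone, racemic) | COC1=C(C(=O)Cc2ccc(O[Si](C)(C)C(C)(C)C)cc2)C(=O)C2=C(OC(C)(C)C=C2)C1CC=C(C)C | intermediate (not isolated)
15 | 2-{4-[(tert-butyldimethylsilyl)oxy]phenyl}-1-[5-hydroxy-7-methoxy-2,2-dimethyl-8-(3-methylbut-2-en-1-yl)-2H-chromen-6-yl]ethan-1-one | COc1c(CC=C(C)C)c2c(C=CC(C)(C)O2)c(O)c1C(=O)Cc1ccc(O[Si](C)(C)C(C)(C)C)cc1 | intermediate
16 | 1-[5-hydroxy-7-methoxy-2,2-dimethyl-8-(3-methylbut-2-en-1-yl)-2H-chromen-6-yl]-2-(4-hydroxyphenyl)ethan-1-one (no stereocentre) | COc1c(CC=C(C)C)c2c(C=CC(C)(C)O2)c(O)c1C(=O)Cc1ccc(O)cc1 | target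

**Totals**

Total step count: 10. Longest linear sequence: 9 steps (steps 1–3 and 5–10; step 4 is a one-step side branch).

**Steps most likely to fail**

Step 5. The tertiary aryl allyl ether may be re-ionised by zerovalent palladium and drift to the linear prenyl ether or to C-allylation at the free ring A carbon, and the ring B phenol may be etherified in part. The fallback sets out from 6: O-alkylation with 3-chloro-3-methylbut-1-yne (K2CO3, KI, CuI, acetone, 50 °C) should give 1-{3-ethenyl-2-hydroxy-6-methoxy-4-[(2-methylbut-3-yn-2-yl)oxy]phenyl}-2-(4-hydroxyphenyl)ethan-1-one F1. Semi-hydrogenation of its alkyne (H2, Pd/CaCO3 poisoned with Pb(OAc)2, quinoline, EtOAc, stopped at one equivalent) comes back to the route at 9.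

Step 9. The prenyl ether may fragment thermally to the phenol and isoprene, or the blocked dienones may be diverted before the second shift reaches C8. The fallback sets out from 9, before the pyran is closed. Ortho-Claisen rearrangement (toluene, 110 °C), for which the future C8 is the only free ortho carbon, should give 1-[3-ethenyl-2,4-dihydroxy-6-methoxy-5-(3-methylbut-2-en-1-yl)phenyl]-2-(4-hydroxyphenyl)ethan-1-one F2. Re-etherification of the same, most acidic hydroxyl with 8 and Pd(PPh3)4 (THF, 0 °C) should give 1-{3-ethenyl-2-hydroxy-6-methoxy-5-(3-methylbut-2-en-1-yl)-4-[(2-methylbut-3-en-2-yl)oxy]phenyl}-2-(4-hydroxyphenyl)ethan-1-one F3. Ring-closing metathesis of F3 with the second-generation Grubbs catalyst (CH2Cl2, 40 °C) comes back to the route at 16 without any protecting group.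

Step 2. Site-selectivity between the carbon flanked by two hydroxyls and the carbon next to the methoxyl may be poor, or a second iodination may follow the first. The fallback sets out from 4 and brings in the future C4 as a formyl carbon. Duff formylation (hexamethylenetetramine, AcOH, 100 °C; then aq. HCl), which in resacetophenone-type ketones is delivered between the two hydroxyls, should give 2,6-dihydroxy-3-[2-(4-hydroxyphenyl)acetyl]-4-methoxybenzaldehyde F4. Wittig methylenation with excess Ph3P=CH2 (from Ph3PCH3Br and KOtBu, THF, 0 °C to rt) comes back to the route at 6.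

**Further compounds**

F1 | step 5 | 1-{3-ethenyl-2-hydroxy-6-methoxy-4-[(2-methylbut-3-yn-2-yl)oxy]phenyl}-2-(4-hydroxyphenyl)ethan-1-one | COc1cc(OC(C)(C)C#C)c(C=C)c(O)c1C(=O)Cc1ccc(O)cc1
F2 | step 9 | 1-[3-ethenyl-2,4-dihydroxy-6-methoxy-5-(3-methylbut-2-en-1-yl)phenyl]-2-(4-hydroxyphenyl)ethan-1-one | COc1c(CC=C(C)C)c(O)c(C=C)c(O)c1C(=O)Cc1ccc(O)cc1
F3 | step 9 | 1-{3-ethenyl-2-hydroxy-6-methoxy-5-(3-methylbut-2-en-1-yl)-4-[(2-methylbut-3-en-2-yl)oxy]phenyl}-2-(4-hydroxyphenyl)ethan-1-one | COc1c(CC=C(C)C)c(OC(C)(C)C=C)c(C=C)c(O)c1C(=O)Cc1ccc(O)cc1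
F4 | step 2 | 2,6-dihydroxy-3-[2-(4-hydroxyphenyl)acetyl]-4-methoxybenzaldehyde | COc1cc(O)c(C=O)c(O)c1C(=O)Cc1ccc(O)cc1
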